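Atoms are numbered as in the bicyclo[4.3.1]decane core (C1, C6 bridgeheads; C10 bridge). The route rests on cutting C1–C9 of the cyclohexene ring: C9 lies β to C7, and C1 is allylic to the C2 methylidene. Hence C7 becomes a ketone and C9 a β-keto radical, released by oxidative opening of a strained cyclopropanol, while C1 is the γ-carbon of a ring allylsilane. One operation closes the six-membered ring across the cycloheptene (6-exo), creates the bridged bicycle, fixes C1 and unveils the methylidene. The precursor is a cycloheptene-1,5-diol carrying a 1-hydroxycyclopropyl group at the future C6 and CH2SiMe3 at C2.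

Key step: step 8

Remark: the core numbers C1–C10 (C11 = methylidene carbon) are kept for the corresponding atoms of every intermediate; Mn(pic)3 (pic = pyridine-2-carboxylate) is assumed to be made beforehand from Mn(OAc)3·2H2O and pyridine-2-carboxylic acid.

Step 1
Reactants: 1 (S)-citronellal
Product: 2 (E)-RAMP hydrazone of citronellal
Conditions: RAMP (1.05 equiv), MgSO4, CH2Cl2, 0 °C → rt
Reagents that add atoms: (R)-1-amino-2-(methoxymethyl)pyrrolidine (RAMP), COC[C@H]1CCCN1N
Why: Hydrazone condensation of an aldehyde runs under neutral conditions, should give the (E)-hydrazone and creates no stereocentre.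

Step 2
Reactants: 2 (E)-RAMP hydrazone of citronellal
Product: 3 α-alkylated RAMP hydrazone (methyl ester)
Conditions: LDA, THF, 0 °C; then methyl bromoacetate, −100 °C → −78 °C
Reagents that add atoms: methyl bromoacetate, COC(=O)CBr
Why: Enders RAMP-hydrazone α-alkylation, in which the methoxy-chelated lithium azaenolate is alkylated on one face only, so the auxiliary sets C5 (3S in the ester) irrespective of the neighbouring methyl-bearing centre.

Step 3
Reactants: 3 α-alkylated RAMP hydrazone
Product: 4 methyl (3S,4S)-3-formyl-4,8-dimethylnon-7-enoate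
Conditions: CuCl2·2H2O, THF, pH 7 phosphate buffer, rt
Reagents that add atoms: water, O
Why: Copper-assisted hydrazone hydrolysis near neutral pH needs no ozone, so both alkenes, the ester and the α-stereocentre of the aldehyde should survive.

Step 4
Reactants: 4 methyl (3S,4S)-3-formyl-4,8-dimethylnon-7-enoate
Product: 6 (4S,5S)-4,5-trans lactone carrying the 2-[(trimethylsilyl)methyl]allyl arm, via open-chain hydroxy ester 5 (not isolated)
Conditions: 2-(chloromethyl)-3-(trimethylsilyl)prop-1-ene, Mg, THF, 0 °C; (−)-Ipc2BOMe, Et2O, −78 °C → rt; then 4, −78 °C; NaBO3·4H2O, THF/H2O, rt; DBU (cat.), CH2Cl2, rt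
Reagents that add atoms: 2-(chloromethyl)-3-(trimethylsilyl)prop-1-ene, C=C(CCl)C[Si](C)(C)C
Why: Brown asymmetric allylboration through a chair transition state sets C4 (S) under reagent control that is matched with the Felkin–Anh preference of the aldehyde, and the γ-hydroxy methyl ester then lactonises to the 4,5-trans lactone.

Step 5
Reactants: 6 (4S,5S)-4,5-trans lactone
Product: 7 all-trans lactone with the (S)-1-hydroxyallyl group at C6
Conditions: LDA, THF, −78 °C; acrolein, −78 °C; AcOH quench at −78 °C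
Reagents that add atoms: acrolein, C=CC=O
Why: Lactone enolate aldol addition (1,2 to acrolein), in which the aldehyde enters anti to the C5 side chain (sets C6) and the ring-fixed (E)-enolate should give, through a Zimmerman–Traxler chair, the anti aldol, that is the (S)-carbinol at C10.

Step 6
Reactants: 7 aldol lactone
Product: 8 bridged bicyclic lactone with ring allylsilane (7-oxabicyclo[4.2.1]non-3-en-8-one)
Conditions: second-generation Grubbs catalyst (10 mol%), 1,4-benzoquinone (20 mol%), toluene (2 mM), 80 °C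
Reagents that add atoms: none
Why: Ring-closing metathesis joins the vinyl group with the 1,1-disubstituted alkene, whose arms are cis on the lactone, so a seven-membered ring bridges the lactone and a trisubstituted ring allylsilane (C1=C2–CH2SiMe3) results without any new stereocentre.

Step 7
Reactants: 8 bridged bicyclic lactone
Product: 9 cyclopropanol cycloheptenediol
Conditions: EtMgBr (5 equiv), Ti(OiPr)4 (0.3 equiv), THF, 0 °C → rt
Reagents that add atoms: ethylmagnesium bromide, CC[Mg]Br
Why: Kulinkovich cyclopropanation, in which the titanacyclopropane made from EtMgBr adds twice to the lactone carbonyl to give the 1-substituted cyclopropanol (C7, C8, C9) and frees the C4 hydroxyl, while the trisubstituted alkenes do not exchange onto titanium and no stereocentre is touched.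

Step 8
Reactants: 9 cyclopropanol cycloheptenediol
Product: 10 bicyclo[4.3.1]decan-7-one diol with C2 methylidene
Conditions: Mn(pic)3 (2.5 equiv; pic = pyridine-2-carboxylate), degassed DMF, 0 °C → rt
Reagents that add atoms: none
Why: Trivalent manganese oxidises the cyclopropanol O–H and the strained ring opens to the primary β-keto radical at C9, which adds to C1 of the ring allylsilane; the tertiary β-silyl radical at C2 is oxidised by a second equivalent to the cation and loses the silyl group to give the C2 methylidene. The closest known reaction type is the oxidative ring opening and radical cyclisation of cyclopropanols with Mn(pic)3, joined to the oxidative radical allylation of allylsilanes. The cyclohexanone ring (C6, C7, C8, C9, C1, C10) closes in the 6-exo-trig mode and thereby bridges the cycloheptene. The only new stereocentre, C1, is dictated by the tether, since the chain anchored at C6 can reach C1 only on the ring face that carries the C6–C7 bond. The step needs attack at C1 and not C2 and an exocyclic alkene: ring size, the lower substitution of C1 and the β-silyl stabilisation of the C2 radical secure the first, and loss of silicon instead of a proton secures the second. Primary radicals are oxidised only slowly by trivalent manganese, so cyclisation should come before oxidation.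

Step 9
Reactants: 10 bicyclic keto diol
Product: 11 bicyclic keto diacetate
Conditions: Ac2O, pyridine, DMAP (cat.), CH2Cl2, rt
Reagents that add atoms: acetic anhydride, CC(=O)OC(C)=O
Why: DMAP-catalysed acylation esterifies both secondary alcohols (including the hindered C10 bridge carbinol) with retention, and the mild base cannot enolise the ketone toward the bridgehead, so no β-elimination is expected.

Step 10
Reactants: 11 bicyclic keto diacetate
Product: 12 C7 enol triflate
Conditions: LiHMDS (1.1 equiv), THF, −78 °C; Comins' reagent, −78 °C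
Reagents that add atoms: Comins' reagent [N-(5-chloropyridin-2-yl)-1,1,1-trifluoro-N-(trifluoromethylsulfonyl)methanesulfonamide], O=S(=O)(N(c1ccc(Cl)cn1)S(=O)(=O)C(F)(F)F)C(F)(F)F
Why: Kinetic enolate O-triflation, in which only the C8 methylene protons are aligned with the carbonyl (the bridgehead C6–H lies near the carbonyl plane) and LiHMDS deprotonates the ketone but not the acetates, so the C7=C8 enol triflate should form regiospecifically when trapped cold.

Step 11
Reactants: 12 C7 enol triflate
Product: 13 target (CNP0197379.1)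
Conditions: Pd(PPh3)4 (5 mol%), CO (3 atm), Bu3SnH (slow addition), LiCl, THF, 50 °C
Reagents that add atoms: carbon monoxide, [C-]#[O+]
Why: Palladium-catalysed reductive carbonylation (Stille formylation) of the alkenyl triflate, by oxidative addition, CO insertion and hydride transfer from tin, should give the enal directly, and neither acetate is allylic so no π-allyl ionisation competes.

Compound list
1 | (S)-(−)-citronellal, (3S)-3,7-dimethyloct-6-enal | O=CC[C@@H](C)CCC=C(C)C | starting material
2 | (2R)-2-(methoxymethyl)-N-[(1E,3S)-3,7-dimethyloct-6-en-1-ylidene]pyrrolidin-1-amine | COC[C@H]1CCCN1/N=C/C[C@@H](C)CCC=C(C)C | intermediate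
3 | methyl (3S,4S)-3-[(E)-{[(2R)-2-(methoxymethyl)pyrrolidin-1-yl]imino}methyl]-4,8-dimethylnon-7-enoate | COC[C@H]1CCCN1/N=C/[C@H]([C@@H](C)CCC=C(C)C)CC(=O)OC | intermediate
4 | methyl (3S,4S)-3-formyl-4,8-dimethylnon-7-enoate | O=C[C@H]([C@@H](C)CCC=C(C)C)CC(=O)OC | intermediate
5 | methyl (3S,4S)-3-[(1S)-1-hydroxy-3-[(trimethylsilyl)methyl]but-3-en-1-yl]-4,8-dimethylnon-7-enoate | COC(=O)C[C@@H]([C@@H](C)CCC=C(C)C)[C@@H](O)CC(=C)C[Si](C)(C)C | intermediate (not isolated)
6 | (4S,5S)-4-[(2S)-6-methylhept-5-en-2-yl]-5-{2-[(trimethylsilyl)methyl]prop-2-en-1-yl}oxolan-2-one | O=C1C[C@@H]([C@@H](C)CCC=C(C)C)[C@H](CC(=C)C[Si](C)(C)C)O1 | intermediate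
7 | (3S,4R,5S)-3-[(1S)-1-hydroxyprop-2-en-1-yl]-4-[(2S)-6-methylhept-5-en-2-yl]-5-{2-[(trimethylsilyl)methyl]prop-2-en-1-yl}oxolan-2-one | O=C1[C@H]([C@@H](O)C=C)[C@@H]([C@@H](C)CCC=C(C)C)[C@H](CC(=C)C[Si](C)(C)C)O1 | intermediate
8 | (1S,2S,6S,9R)-2-hydroxy-9-[(2S)-6-methylhept-5-en-2-yl]-4-[(trimethylsilyl)methyl]-7-oxabicyclo[4.2.1]non-3-en-8-one | O=C1O[C@H]2CC(C[Si](C)(C)C)=C[C@H](O)[C@@H]1[C@H]2[C@@H](C)CCC=C(C)C | intermediate
9 | (1S,5S,6R,7S)-7-(1-hydroxycyclopropyl)-6-[(2S)-6-methylhept-5-en-2-yl]-3-[(trimethylsilyl)methyl]cyclohept-2-ene-1,5-diol | OC1(CC1)[C@@H]2[C@@H](O)C=C(C[Si](C)(C)C)C[C@H](O)[C@@H]2[C@@H](C)CCC=C(C)C | intermediate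
10 | (1R,4S,5R,6S,10S)-4,10-dihydroxy-2-methylidene-5-[(2S)-6-methylhept-5-en-2-yl]bicyclo[4.3.1]decan-7-one | C=C1C[C@H](O)[C@H]([C@@H](C)CCC=C(C)C)[C@@H]2C(=O)CC[C@H]1[C@@H]2O | intermediate
11 | (1R,4S,5R,6S,10S)-2-methylidene-5-[(2S)-6-methylhept-5-en-2-yl]-7-oxobicyclo[4.3.1]decane-4,10-diyl diacetate | C=C1C[C@H](OC(C)=O)[C@H]([C@@H](C)CCC=C(C)C)[C@@H]2C(=O)CC[C@H]1[C@@H]2OC(C)=O | intermediate
12 | (1R,4S,5R,6S,10S)-2-methylidene-5-[(2S)-6-methylhept-5-en-2-yl]-7-{[(trifluoromethyl)sulfonyl]oxy}bicyclo[4.3.1]dec-7-ene-4,10-diyl diacetate | C=C1C[C@H](OC(C)=O)[C@H]([C@@H](C)CCC=C(C)C)[C@@H]2C(OS(=O)(=O)C(F)(F)F)=CC[C@H]1[C@@H]2OC(C)=O | intermediate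
13 | (1R,4S,5R,6R,10S)-7-formyl-2-methylidene-5-[(2S)-6-methylhept-5-en-2-yl]bicyclo[4.3.1]dec-7-ene-4,10-diyl diacetate | C=C1C[C@H](OC(C)=O)[C@H]([C@@H](C)CCC=C(C)C)[C@@H]2C(C=O)=CC[C@H]1[C@@H]2OC(C)=O | target

Total step count: 11. Longest linear sequence: 11 steps, from (S)-citronellal.

Steps most likely to fail

1. Step 8. The primary C9 radical may abstract the C10 carbinol hydrogen (1,5-hydrogen transfer) or be quenched before it cyclises, and oxidation and desilylation of the C2 radical may lag. The fallback closes the same bond by a polar route, sets out from 8 and comes back at 10. Aminolysis of the lactone with Me(MeO)NH·HCl and AlMe3 should give the Weinreb amide diol F1. Silylation with TBSOTf and 2,6-lutidine should give the bis-silyl ether F2. Vinylmagnesium bromide should convert it into the vinyl ketone F3. EtAlCl2 in toluene at −78 °C should then trigger an intramolecular Hosomi–Sakurai conjugate allylation (C1 of the allylsilane onto C9 of the enone) to the bicyclic bis-silyl ketone F4. HF·pyridine should finally give 10.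

2. Step 6. Closure to a bridged, trisubstituted cycloalkene may stall, or lose out to oligomerisation or to metathesis at the side-chain alkene. The fallback sets out from 7 and comes back at 10, bypassing 8 and 9. The lactone is opened first with Me(MeO)NH·HCl and AlMe3 to the acyclic Weinreb amide diol F5, which is silylated with TBSOTf to the acyclic bis-silyl ether F6. Metathesis with the second-generation Grubbs catalyst should now close an unbridged cycloheptene, the bis-silyl ether F2. F2 is then carried through the vinyl ketone F3 and the bicyclic bis-silyl ketone F4 to 10 as described above.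

3. Step 5. Poor facial selectivity at the aldehyde would give a mixture of C10 carbinol epimers. The fallback sets out from 6 and comes back at 7. The unwanted (R)-carbinol epimer F7 is separated and inverted by Mitsunobu esterification (4-nitrobenzoic acid, PPh3, DIAD, THF, 0 °C) to the 4-nitrobenzoate F8, which K2CO3 in MeOH at 0 °C should cleave to 7.

Further compounds
F1 | step 8 | (1S,2S,6S,7R)-2,6-dihydroxy-N-methoxy-N-methyl-7-[(2S)-6-methylhept-5-en-2-yl]-4-[(trimethylsilyl)methyl]cyclohept-3-ene-1-carboxamide | CON(C)C(=O)[C@@H]1[C@@H](O)C=C(C[Si](C)(C)C)C[C@H](O)[C@@H]1[C@@H](C)CCC=C(C)C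
F2 | step 8 | (1S,2S,6S,7R)-2,6-bis{[tert-butyl(dimethyl)silyl]oxy}-N-methoxy-N-methyl-7-[(2S)-6-methylhept-5-en-2-yl]-4-[(trimethylsilyl)methyl]cyclohept-3-ene-1-carboxamide | CON(C)C(=O)[C@@H]1[C@@H](O[Si](C)(C)C(C)(C)C)C=C(C[Si](C)(C)C)C[C@H](O[Si](C)(C)C(C)(C)C)[C@@H]1[C@@H](C)CCC=C(C)C
F3 | step 8 | 1-[(1S,2S,6S,7R)-2,6-bis{[tert-butyl(dimethyl)silyl]oxy}-7-[(2S)-6-methylhept-5-en-2-yl]-4-[(trimethylsilyl)methyl]cyclohept-3-en-1-yl]prop-2-en-1-one | C=CC(=O)[C@@H]1[C@@H](O[Si](C)(C)C(C)(C)C)C=C(C[Si](C)(C)C)C[C@H](O[Si](C)(C)C(C)(C)C)[C@@H]1[C@@H](C)CCC=C(C)C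
F4 | step 8 | (1R,4S,5R,6S,10S)-4,10-bis{[tert-butyl(dimethyl)silyl]oxy}-2-methylidene-5-[(2S)-6-methylhept-5-en-2-yl]bicyclo[4.3.1]decan-7-one | C=C1C[C@H](O[Si](C)(C)C(C)(C)C)[C@H]([C@@H](C)CCC=C(C)C)[C@@H]2C(=O)CC[C@H]1[C@@H]2O[Si](C)(C)C(C)(C)C
F5 | step 6 | (2S,3R,4S)-4-hydroxy-2-[(1S)-1-hydroxyprop-2-en-1-yl]-N-methoxy-N-methyl-3-[(2S)-6-methylhept-5-en-2-yl]-6-[(trimethylsilyl)methyl]hept-6-enamide | CON(C)C(=O)[C@H]([C@@H](O)C=C)[C@@H]([C@@H](C)CCC=C(C)C)[C@@H](O)CC(=C)C[Si](C)(C)C
F6 | step 6 | (2S,3R,4S)-4-{[tert-butyl(dimethyl)silyl]oxy}-2-[(1S)-1-{[tert-butyl(dimethyl)silyl]oxy}prop-2-en-1-yl]-N-methoxy-N-methyl-3-[(2S)-6-methylhept-5-en-2-yl]-6-[(trimethylsilyl)methyl]hept-6-enamide | CON(C)C(=O)[C@H]([C@@H](O[Si](C)(C)C(C)(C)C)C=C)[C@@H]([C@@H](C)CCC=C(C)C)[C@@H](O[Si](C)(C)C(C)(C)C)CC(=C)C[Si](C)(C)C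
F7 | step 5 | (3S,4R,5S)-3-[(1R)-1-hydroxyprop-2-en-1-yl]-4-[(2S)-6-methylhept-5-en-2-yl]-5-{2-[(trimethylsilyl)methyl]prop-2-en-1-yl}oxolan-2-one | O=C1[C@H]([C@H](O)C=C)[C@@H]([C@@H](C)CCC=C(C)C)[C@H](CC(=C)C[Si](C)(C)C)O1
F8 | step 5 | (1S)-1-[(3S,4R,5S)-4-[(2S)-6-methylhept-5-en-2-yl]-2-oxo-5-{2-[(trimethylsilyl)methyl]prop-2-en-1-yl}oxolan-3-yl]prop-2-en-1-yl 4-nitrobenzoate | O=C1[C@H]([C@@H](OC(=O)c2ccc(cc2)[N+](=O)[O-])C=C)[C@@H]([C@@H](C)CCC=C(C)C)[C@H](CC(=C)C[Si](C)(C)C)O1
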